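- Target has to pass open intermediate by the end for a flask to hold more of target. Thursday's run has 4% of its substrate left at 120 min, so we treat the charge as shared between those two, and target then needs about half of it by the end, a mean pace in dusk of 0.00708 M/h.

| flask | substrate | reagent | free catalyst | remark | time |
|---|---|---|---|---|---|
| Monday's | 0.085 M | 0.10 M | 2.3 mM | run made earlier |  |
| Thursday's | 0.043 M | 0.153 M | 2.3 mM | run made earlier |  |
| dusk | 0.085 M | 0.153 M | 2.3 mM |  | 6.0 h |
| noon | 0.085 M | 0.153 M | 2.8 mM |  | 6.0 h |
| winter | 0.085 M | 0.153 M | 3.3 mM |  | 6.0 h |

| run | time / min | target / % | substrate / % | open intermediate / % |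
|---|---|---|---|---|
| Monday's | 8.00 | 0 | 77 | 24 |
| Monday's | 25.0 | 2 | 49 | 51 |
| Monday's | 40.0 | 3 | 35 | 58 |
| Monday's | 60.0 | 8 | 20 | 68 |
| Monday's | 90.0 | 6 | 12 | 76 |
| Monday's | 120 | 13 | 8 | 83 |
| Thursday's | 8.00 | 0 | 72 | 21 |
| Thursday's | 25.0 | 1 | 46 | 50 |
| Thursday's | 40.0 | 7 | 31 | 64 |
| Thursday's | 60.0 | 9 | 19 | 70 |
| Thursday's | 90.0 | 15 | 9 | 74 |
| Thursday's | 120 | 17 | 4 | 71 |

(readings scatter by 2 percentage points)

- which of these there is most of at the end, counted by the substrate in it, dusk (open intermediate / substrate / target)
- which of these there is most of at the end, counted by the substrate in it, noon (open intermediate / substrate / target)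
- which of these there is most of at the end, counted by the substrate in it, winter (open intermediate / substrate / target)
- the largest of these amounts at the end, in percent of the substrate charged, dusk
- the largest of these amounts at the end, in percent of the substrate charged, noon
- the largest of these amounts at the end, in percent of the substrate charged, winter

- the earlier runs were read with a standard deviation of 2 percentage points
- what may be going on: free catalyst -> spent catalyst A; free catalyst + open intermediate <-> catalyst intermediate; substrate + free catalyst -> free catalyst + open intermediate; reagent + catalyst intermediate -> free catalyst + target; free catalyst + target -> spent catalyst B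
- no earlier run changes the charge of free catalyst; that part of a forecast is a guess

- From 25.0 min to 120 min Monday's run makes target at 0.00591 M/h and Thursday's at 0.00435 M/h.
- We freeze the pace as proportional to reagent and to substrate charged. Monday's reading then becomes 0.00904 M/h for dusk and Thursday's 0.00859 M/h, two separate flasks, and we take their mean, 0.00881 M/h, as the early pace.
- So dusk needs 0.804. This is the needed keep, the share of the early pace that the mean pace over the whole time must hold for target to pass.
- If the pace also follows the catalyst charge, which is a guess no earlier run tests, noon needs 0.660 and winter 0.560.
- As a reading of how much survives, the substrate's pseudo-first-order constant after 60.0 min stands at 0.801 of its earlier value, on the mean of both runs. We expect less than that over the whole time, so we commit to open intermediate in dusk and target in winter, and leave noon open.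
- The forecast differs: it gives open intermediate in dusk at 67%, in noon at 60% and in winter at 54%, though it too holds that “Target scales roughly with catalyst charge”.

    free catalyst → spent catalyst A (k = 0.140 /h)
    free catalyst + open intermediate ⇌ catalyst intermediate (K = 26.0 /M, k = 220 /M/h)
    substrate + free catalyst → free catalyst + open intermediate (k = 1000 /M/h)
    reagent + catalyst intermediate → free catalyst + target (k = 72.0 /M/h)
    free catalyst + target → spent catalyst B (k = 1.20 /M/h)

- Dusk ends with open intermediate at 53.6%, noon with target at 52.8%, and winter with target at 59.1%.
- Taken on the early pace as read, and for noon and winter on our guessed scaling with catalyst charge, the realised keep is 0.731 in dusk against 0.804 needed, 0.698 in noon against 0.660, and 0.662 in winter against 0.560.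
- The neighbour of noon with 0.061 M of reagent, its early pace scaled down with the reagent, needs a keep of 1.66, more than the whole of that pace, and that neighbour ends with open intermediate at 70.2% and target at 28.4%.
- Noon has not come to rest: at 60.0 h its open intermediate has gone from 46.3% to 23.0%, and its target stands at 76.2%.

The runs are calculated for substances that don't exist, and the scatter is random.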